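Readings and results stem from a simulated flask for an exercise; the scatter is artificial.

Nobody can read the share of G in alpha off an earlier run: those runs stood at 35 °C and 52 °C, and alpha stands hotter, at 65 °C.

| flask | Q | E | D | temperature | remark | time |
|---|---|---|---|---|---|---|
| dusk | 0.0067 M | 1.5 equiv | 1.4 mol% | 35 °C | run made earlier |  |
| noon | 0.015 M | 1.5 equiv | 1.4 mol% | 52 °C | run made earlier |  |
| dawn | 0.010 M | 1.5 equiv | 2.1 mol% | 35 °C | run made earlier |  |
| zeta | 0.010 M | 1.50 equiv | 1.4 mol% |  | at 40 °C until 40 min, from then on at 65 °C | 1.0 h |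
| epsilon | 0.010 M | 1.50 equiv | 1.4 mol% | 40 °C |  | 1.0 h |
| alpha | 0.010 M | 1.50 equiv | 1.4 mol% | 65 °C |  | 1.0 h |

| run | time / min | G / % | Z / % |
|---|---|---|---|
| dusk | 2.50 | 0 | 0.2 |
| dusk | 8.00 | 0.1 | 0 |
| dusk | 12.0 | 0.9 | 0 |
| dusk | 20.0 | 0.7 | 0.4 |
| dusk | 30.0 | 3.1 | 1.2 |
| dusk | 40.0 | 4.9 | 1.1 |
| noon | 1.33 | 0.1 | 0.4 |
| noon | 4.00 | 4.5 | 1.2 |
| noon | 6.00 | 7.0 | 1.5 |
| noon | 12.0 | 18.1 | 4.9 |
| noon | 15.0 | 21.4 | 8.1 |
| noon | 20.0 | 27.5 | 13.7 |
| dawn | 3.00 | 0 | 0.6 |
| dawn | 10.0 | 2.7 | 0.8 |
| dawn | 15.0 | 4.8 | 0.9 |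
| dawn | 25.0 | 9.8 | 2.1 |
| dawn | 40.0 | 17.7 | 6.5 |

(each reading ± 0.5 percentage points)

- the flask that comes out highest in share of G in all that became G or Z, or "all alike" when all lie within 1.5 percentage points (zeta / epsilon / alpha / all alike)
- share of G in all that became G or Z, zeta
- share of G in all that became G or Z, epsilon
- share of G in all that became G or Z, alpha



*Where does Z come from?* From G, as far as the readings show: in the noon run Z gains faster late, with much G standing, than early.

*What do you count?* Turnovers of G on D. The Z gained per minute, divided by the G standing, says how often, net, a G is turned over. Late in the dawn run that reads 0.0213 min⁻¹, and late in the noon run 0.0482 min⁻¹. Both flasks hold the same c(D), 2.10 × 10⁻⁴ M, but they differ in c(Q) as well as in temperature; I assume that c(Q) does not enter a rate per G, and on that assumption I lay the difference to temperature.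

*And at other temperatures?* This is my own reckoning. I take the rate as proportional to c(D), and I let its logarithm run straight with temperature. For c(D) of 1.40 × 10⁻⁴ M that gives 0.0181 min⁻¹ at 40 °C and 0.0600 min⁻¹ at 65 °C. Multiplied by the time spent, epsilon counts 1.08, zeta 1.92 and alpha 3.60. That count, the rate per G times the time at each temperature, I call turns. Alpha has the most, epsilon the fewest, so I rank epsilon first, then zeta, then alpha.

*Does the share keep falling with turns?* I cannot say. The noon run's last reading counts 0.965 turns with a share of 66.7%, and alpha lies beyond it. I commit to the order, not to a share for alpha.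

The forecast named epsilon, with 63% for zeta, 68% for epsilon and 35% for alpha, and said of alpha: “The share is very uncertain”.

The flasks give 60.4% for zeta, 68.4% for epsilon and 57.4% for alpha, so epsilon stands highest, and alpha lies 22 percentage points above the forecast.

    Q + D → D + J (k = 373 L mol⁻¹ min⁻¹, Ea = 56.0 kJ mol⁻¹)
    G + D ⇌ Z + D, rate k2*[D]*[G] forward; the back reaction follows from the equilibrium constant (K = 0.780, k = 200 L mol⁻¹ min⁻¹, Ea = 49.0 kJ mol⁻¹, ΔH = 0 kJ mol⁻¹)
    E + D + J → D + G (k = 5200 L² mol⁻² min⁻¹, Ea = 41.0 kJ mol⁻¹)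
    (constants at 40 °C)

G and Z interconvert, and in epsilon their relaxation half-life by that step alone, both ways together, is 0.181 h at 1.00 h, short against the flask's 1.0 h. Left ten times as long, zeta shows 56.2%, epsilon 56.3% and alpha 56.2%, the share under thermodynamic control. Counted in turns, epsilon has 1.08 and shows 68.4%, zeta has 1.92 and shows 60.4%, and alpha has 3.60 and shows 57.4%. The neighbour of epsilon with 0.040 M of Q, loadings held, counts 4.34 turns and shows 56.4%.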